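**Retrosynthetic overview**
1. Target ⇐ double epoxidation (last step) of the (3E,7E)-macrocyclic diene enone; the C12(=C18)–C13 enone ⇐ a 13,18-diol carried as an acetonide.
2. Twelve-membered ring ⇐ C5–C6 bond: intramolecular alkylation of a C6 allylic sulfone anion by a C5 allylic bromide, then Pd-catalysed desulfonylation.
3. C11 arm ⇐ C10 aldehyde: Roskamp homologation, ketoreductase reduction (sets C10), alkyne, Zr-catalysed carboalumination (E-C7=C8). C1 arm ⇐ vinyl: hydroboration, Wittig (E-C3=C4).
4. Ring A ⇐ 4,4-dimethylcyclohexane-1,3-dione: Stork–Danheiser transposition, Saegusa oxidation, Rh/(S)-BINAP vinyl addition (first stereocentre), CuH reduction/hydroxymethylation (cis arms, C18 on C12).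
5. Ring order: six-membered ring A first, twelve-membered ring second, the two oxiranes last.

Convention and assumption: atoms carry verticillane numbers (C1/C11 bridgeheads, C15 = CMe2, C12=C18, C13 = ketone carbon, C10 = acetoxy carbon, C19 on C8, C20 on C4); PMB = 4-methoxybenzyl, TBS = tert-butyldimethylsilyl; (tributylstannyl)methanol and an (R)-selective ketoreductase from a screening panel are taken as commercially available.

Step 1
Reactants: 1 (tributylstannyl)methanol; 2 4-methoxybenzyl chloride
Product: 3 tributyl{[(4-methoxybenzyl)oxy]methyl}stannane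
Conditions: NaH, Bu4NI (cat.), THF/DMF, 0 °C to rt
Reagents that add atoms: none
Why: Williamson ether synthesis in which the sodium alkoxide of the stannylmethanol displaces the benzylic chloride under iodide catalysis, with no stereocentre involved.

Step 2
Reactants: 4 4,4-dimethylcyclohexane-1,3-dione
Product: 5 3-isobutoxy-6,6-dimethylcyclohex-2-en-1-one
Conditions: i-BuOH, TsOH·H2O (cat.), toluene, reflux, Dean–Stark
Reagents that add atoms: 2-methylpropan-1-ol, CC(C)CO
Why: Acid-catalysed vinylogous esterification with azeotropic removal of water, in which the alcohol enters at the carbonyl remote from the gem-dimethyl group so that the ketone next to the quaternary carbon stays free (the minor regioisomer is removed by chromatography).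

Step 3
Reactants: 5 3-isobutoxy-6,6-dimethylcyclohex-2-en-1-one; 3 tributyl{[(4-methoxybenzyl)oxy]methyl}stannane
Product: 8 3-{[(4-methoxybenzyl)oxy]methyl}-4,4-dimethylcyclohex-2-en-1-one, via [(4-methoxybenzyl)oxy]methyllithium 6 (not isolated), via carbinol adduct 7 (not isolated)
Conditions: 3, n-BuLi, THF, −78 °C; then 5, −78 to 0 °C; then 1 M HCl, THF, rt
Reagents that add atoms: none
Why: Stork–Danheiser alkylative carbonyl transposition in which tin–lithium exchange gives Still's alkoxymethyllithium, this adds 1,2 to the remaining ketone, and acid hydrolysis of the enol ether with loss of water delivers the 3-substituted enone carrying the future C10 on the future C11 (the carbinol centre of 7 is racemic and is destroyed in the same flask).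

Step 4
Reactants: 8 3-{[(4-methoxybenzyl)oxy]methyl}-4,4-dimethylcyclohex-2-en-1-one
Product: 9 {[5-({[(4-methoxybenzyl)oxy]}methyl)-4,4-dimethylcyclohexa-1,5-dien-1-yl]oxy}trimethylsilane
Conditions: LiN(i-Pr)2, Me3SiCl (in situ quench), THF, −78 °C
Reagents that add atoms: chlorotrimethylsilane, C[Si](C)(C)Cl
Why: Kinetic deprotonation of the enone at its alpha-prime CH2 (the ring gamma carbon is quaternary) and O-silylation give the cross-conjugated 2-silyloxydiene regiospecifically.

Step 5
Reactants: 9 {[5-({[(4-methoxybenzyl)oxy]}methyl)-4,4-dimethylcyclohexa-1,5-dien-1-yl]oxy}trimethylsilane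
Product: 10 3-{[(4-methoxybenzyl)oxy]methyl}-4,4-dimethylcyclohexa-2,5-dien-1-one
Conditions: Pd(OAc)2 (1.05 equiv), MeCN, rt
Reagents that add atoms: none
Why: Saegusa–Ito oxidation in which the palladium enolate formed from the silyl enol ether undergoes beta-hydride elimination to the achiral cross-conjugated dienone, the PMB ether being inert to divalent palladium.

Step 6
Reactants: 10 3-{[(4-methoxybenzyl)oxy]methyl}-4,4-dimethylcyclohexa-2,5-dien-1-one; 11 potassium trifluoro(vinyl)borate
Product: 12 (5S)-3-{[(4-methoxybenzyl)oxy]methyl}-4,4-dimethyl-5-vinylcyclohex-2-en-1-one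
Conditions: [Rh(cod)2]BF4 (3 mol%), (S)-BINAP (3.3 mol%), Et3N, toluene/H2O 10:1, 60 °C
Reagents that add atoms: none
Why: Hayashi–Miyaura rhodium-catalysed asymmetric 1,4-addition in which the vinylrhodium–(S)-BINAP complex adds only to the beta-unsubstituted enone arm, with the facial sense by which (S)-BINAP gives (S)-3-substituted cyclohexanones from cyclohex-2-enone, and so creates the first stereocentre (C1 of the target) before water protonates the rhodium enolate.

Step 7
Reactants: 12 (5S)-3-{[(4-methoxybenzyl)oxy]methyl}-4,4-dimethyl-5-vinylcyclohex-2-en-1-one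
Product: 14 (2R,3S,5S)-2-(hydroxymethyl)-3-{[(4-methoxybenzyl)oxy]methyl}-4,4-dimethyl-5-vinylcyclohexan-1-one, via dimethylphenylsilyl enol ether 13 (not isolated)
Conditions: [(Ph3P)CuH]6 (5 mol% Cu), 1,2-(Ph2P)2C6H4 (5 mol%), PhMe2SiH (1.5 equiv), toluene, rt; then 37% aq. HCHO, Yb(OTf)3 (10 mol%), THF, rt
Reagents that add atoms: formaldehyde, C=O
Why: Copper hydride-catalysed 1,4-hydrosilylation followed by a Mukaiyama aldol hydroxymethylation, in which hydride enters C11 axially on the face opposite the C1 vinyl group and the axial C15 methyl (forcing the CH2OPMB arm cis to the vinyl group) and the regiodefined silyl enol ether then takes formaldehyde at C12, never at C14, anti to the C11 arm.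

Step 8
Reactants: 14 (2R,3S,5S)-2-(hydroxymethyl)-3-{[(4-methoxybenzyl)oxy]methyl}-4,4-dimethyl-5-vinylcyclohexan-1-one
Product: 15 (1R,2R,3S,5S)-2-(hydroxymethyl)-3-{[(4-methoxybenzyl)oxy]methyl}-4,4-dimethyl-5-vinylcyclohexan-1-ol
Conditions: LiBH(s-Bu)3 (2.5 equiv), THF, −78 °C; then H2O
Reagents that add atoms: none
Why: Diastereoselective ketone reduction in which the bulky trialkylborohydride attacks C13 from the equatorial direction and gives the axial alcohol cis to the C12 hydroxymethyl group, a temporary stereocentre that is erased when C13 is reoxidised in step 31.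

Step 9
Reactants: 15 (1R,2R,3S,5S)-2-(hydroxymethyl)-3-{[(4-methoxybenzyl)oxy]methyl}-4,4-dimethyl-5-vinylcyclohexan-1-ol
Product: 16 13,18-O-isopropylidene acetal of 15 (cis-fused acetonide, C1 vinyl, C11 CH2OPMB)
Conditions: Me2C(OMe)2, PPTS (cat.), CH2Cl2, rt
Reagents that add atoms: 2,2-dimethoxypropane, COC(C)(C)OC
Why: Acid-catalysed transacetalisation ties the cis-1,3-diol into a cis-fused isopropylidene acetal that masks C13 and C18 together through all basic, reducing and organometallic steps.

Step 10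
Reactants: 16 13,18-O-isopropylidene acetal of 15
Product: 17 acetonide alcohol (C11 bears CH2OH = C10)
Conditions: DDQ, CH2Cl2/pH 7 buffer 10:1, 0 °C
Reagents that add atoms: none
Why: Oxidative cleavage of the PMB ether by DDQ (hydride abstraction from the electron-rich benzylic position, then hydrolysis of the oxocarbenium ion) frees the C10 alcohol without touching the acetonide or the vinyl group.

Step 11
Reactants: 17 acetonide alcohol
Product: 18 acetonide aldehyde (C11 bears CHO = C10)
Conditions: Dess–Martin periodinane, NaHCO3, CH2Cl2, 0 °C to rt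
Reagents that add atoms: none
Why: Dess–Martin oxidation under buffered, non-enolising conditions gives the C10 aldehyde with C11 unchanged.

Step 12
Reactants: 18 acetonide aldehyde; 19 ethyl diazoacetate
Product: 20 acetonide beta-keto ester (C11–C(=O)–CH2–CO2Et)
Conditions: SnCl2 (10 mol%), CH2Cl2, rt
Reagents that add atoms: none
Why: Roskamp reaction in which tin dichloride-promoted addition of the diazo ester to the aldehyde and a 1,2-hydride shift with loss of nitrogen give the beta-keto ester, adding C9 and C8 without base and so without epimerisation at C11.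

Step 13
Reactants: 20 acetonide beta-keto ester
Product: 21 acetonide beta-hydroxy ester with (R)-configured carbinol C10
Conditions: ketoreductase (KRED, (R)-selective), NADP+ (cat.), i-PrOH (10 vol%), DMSO (5 vol%), 0.1 M KH2PO4/K2HPO4 buffer pH 7.0, 30 °C
Reagents that add atoms: none
Why: Enzymatic asymmetric reduction by a ketoreductase in which NADPH held in the active site delivers hydride to a single face of the C10 ketone, so the (10R) carbinol is set by the enzyme and not by the substrate, isopropanol regenerates the cofactor, and material from the minor enantiomer of step 6 becomes a separable diastereomer.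

Step 14
Reactants: 21 acetonide beta-hydroxy ester
Product: 22 TBS ether of 21
Conditions: TBSOTf, 2,6-lutidine, CH2Cl2, −78 to 0 °C
Reagents that add atoms: tert-butyldimethylsilyl trifluoromethanesulfonate, CC(C)(C)[Si](C)(C)OS(=O)(=O)C(F)(F)F
Why: Silylation of the hindered secondary alcohol with the silyl triflate protects C10-OH for the reductions and carbanion chemistry ahead, and no stereocentre is touched.

Step 15
Reactants: 22 TBS ether of 21
Product: 23 beta-silyloxy aldehyde (C8 aldehyde)
Conditions: i-Bu2AlH (1.1 equiv), CH2Cl2, −78 °C; aq. KNaC4H4O6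
Reagents that add atoms: none
Why: Low-temperature DIBAL reduction stops at the aldehyde because the tetrahedral aluminium hemiacetal survives until aqueous work-up.

Step 16
Reactants: 23 beta-silyloxy aldehyde
Product: 24 terminal alkyne (C8≡C7)
Conditions: dimethyl (1-diazo-2-oxopropyl)phosphonate, K2CO3, MeOH, 0 °C to rt
Reagents that add atoms: dimethyl (1-diazo-2-oxopropyl)phosphonate, CC(=O)C(=[N+]=[N-])P(=O)(OC)OC
Why: Seyferth–Gilbert homologation in the Ohira–Bestmann variant, in which the diazomethylphosphonate anion generated in situ converts the aldehyde into the terminal alkyne (adding C7) under mild carbonate conditions.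

Step 17
Reactants: 24 terminal alkyne
Product: 27 (E)-allylic alcohol of the C11 arm (C6-OH), via alkenyldimethylalane 25 (not isolated), via lithium alkenylalanate 26 (not isolated)
Conditions: Me3Al (2.5 equiv), Cp2ZrCl2 (0.25 equiv), H2O (1 equiv), CH2Cl2, −20 °C to rt; then n-BuLi, THF, −78 °C; (CH2O)n, −78 °C to rt; aq. KNaC4H4O6
Reagents that add atoms: trimethylaluminium, C[Al](C)C; formaldehyde (as paraformaldehyde), C=O
Why: Negishi zirconium-catalysed carboalumination in which methyl and aluminium add syn across the terminal alkyne with aluminium on the terminal carbon, fixing the E geometry of C7=C8 and installing C19, after which the derived alanate adds to formaldehyde with retention to give the allylic alcohol (C6).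

Step 18
Reactants: 27 (E)-allylic alcohol of the C11 arm
Product: 28 (E)-allylic bromide (C6-Br)
Conditions: CBr4, PPh3, CH2Cl2, 0 °C
Reagents that add atoms: tetrabromomethane, BrC(Br)(Br)Br
Why: Appel reaction, an SN2 displacement of the alkoxyphosphonium ion by bromide at the primary allylic carbon without allylic transposition or loss of olefin geometry.

Step 19
Reactants: 28 (E)-allylic bromide
Product: 29 (E)-allylic phenyl sulfone (C6-SO2Ph)
Conditions: PhSO2Na, DMF, rt
Reagents that add atoms: sodium benzenesulfinate, [Na+].[O-]S(=O)c1ccccc1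
Why: SN2 S-alkylation of the sulfinate at the primary allylic bromide gives the allylic sulfone that will serve as the C6 carbanion precursor.

Step 20
Reactants: 29 (E)-allylic phenyl sulfone
Product: 31 primary alcohol at C3 (C1 arm = CH2CH2OH), via B-alkyl-9-BBN adduct 30 (not isolated)
Conditions: 9-BBN (1.5 equiv), THF, 0 °C to rt; then 3 M NaOH, 30% H2O2, 0 °C
Reagents that add atoms: hydrogen peroxide, OO
Why: Brown hydroboration–oxidation in which 9-BBN adds anti-Markovnikov to the monosubstituted vinyl group far faster than to the trisubstituted alkene and oxidation of the C–B bond gives the primary alcohol (C3).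

Step 21
Reactants: 31 primary alcohol at C3
Product: 32 aldehyde at C3 (C1 arm = CH2CHO)
Conditions: Dess–Martin periodinane, NaHCO3, CH2Cl2, rt
Reagents that add atoms: none
Why: Dess–Martin oxidation of the primary alcohol to the aldehyde, with the sulfone, silyl ether and acetonide inert.

Step 22
Reactants: 32 aldehyde at C3; 33 ethyl 2-(triphenyl-λ5-phosphanylidene)propanoate
Product: 34 (E)-enoate (C1 arm = CH2CH=C(CH3)CO2Et)
Conditions: toluene, 80 °C
Reagents that add atoms: none
Why: Wittig olefination with a stabilised ylide gives the (E)-trisubstituted enoate, which sets the E geometry of C3=C4 and brings in C4, C5 and C20.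

Step 23
Reactants: 34 (E)-enoate
Product: 35 (E)-allylic alcohol of the C1 arm (C5-OH)
Conditions: i-Bu2AlH (2.5 equiv), CH2Cl2, −78 °C; aq. KNaC4H4O6
Reagents that add atoms: none
Why: DIBAL 1,2-reduction of the conjugated ester to the allylic alcohol, with the sulfone untouched at low temperature.

Step 24
Reactants: 35 (E)-allylic alcohol of the C1 arm
Product: 36 (E)-allylic bromide of the C1 arm (C5-Br)
Conditions: CBr4, PPh3, CH2Cl2, 0 °C
Reagents that add atoms: tetrabromomethane, BrC(Br)(Br)Br
Why: Appel bromination of the primary allylic alcohol by SN2 gives the electrophilic partner for ring closure.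

Step 25
Reactants: 36 (E)-allylic bromide of the C1 arm
Product: 37 macrocyclic sulfone (C5–C6 bond closed, PhSO2 on C6, both C6 epimers)
Conditions: KN(SiMe3)2 (1.3 equiv), THF, −78 to 0 °C, syringe-pump addition of 36 (final 1 mM)
Reagents that add atoms: none
Why: Intramolecular alkylation of a sulfone-stabilised allylic carbanion (Julia-type sulfone coupling) in which, under high dilution, the C6 anion attacks through its alpha carbon the primary allylic bromide at C5 and closes the twelve-membered ring across the cis arms of ring A with both E alkenes preformed, the C6 epimers both being carried on.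

Step 26
Reactants: 37 macrocyclic sulfone
Product: 38 (3E,7E)-macrocyclic diene with 10-OTBS and the 13,18-acetonide
Conditions: PdCl2(dppp) (5 mol%), LiBHEt3 (2.5 equiv), THF, 0 °C
Reagents that add atoms: none
Why: Palladium-catalysed reductive desulfonylation in which zerovalent palladium ionises the allylic sulfone and hydride is delivered to the less substituted terminus (C6) of the allyl complex, so the E-C7=C8 alkene stays in place and the C6 stereocentre disappears.

Step 27
Reactants: 38 (3E,7E)-macrocyclic diene with 10-OTBS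
Product: 39 macrocyclic C10 alcohol (13,18-acetonide)
Conditions: Bu4NF, THF, 50 °C
Reagents that add atoms: none
Why: Fluoride-mediated cleavage of the silyl ether, driven by the strength of the Si–F bond, liberates C10-OH.

Step 28
Reactants: 39 macrocyclic C10 alcohol
Product: 40 macrocyclic C10 acetate (13,18-acetonide)
Conditions: Ac2O, DMAP, Et3N, CH2Cl2, rt
Reagents that add atoms: acetic anhydride, CC(=O)OC(C)=O
Why: DMAP-catalysed acylation installs the C10 acetate of the target with retention at C10.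

Step 29
Reactants: 40 macrocyclic C10 acetate
Product: 41 (3E,7E)-10-acetoxyverticilla-3,7-diene-13,18-diol
Conditions: PPTS, MeOH, 40 °C
Reagents that add atoms: none
Why: Acid-catalysed transacetalisation with methanol removes the isopropylidene acetal while the acetate and the trisubstituted alkenes survive.

Step 30
Reactants: 41 (3E,7E)-10-acetoxyverticilla-3,7-diene-13,18-diol
Product: 42 18-O-tosylate of 41
Conditions: TsCl (1.2 equiv), pyridine, CH2Cl2, 0 °C
Reagents that add atoms: 4-methylbenzenesulfonyl chloride, Cc1ccc(cc1)S(=O)(=O)Cl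
Why: Chemoselective sulfonylation in which the primary C18 hydroxyl reacts far faster than the hindered axial secondary C13 hydroxyl.

Step 31
Reactants: 42 18-O-tosylate of 41
Product: 44 (1R,3E,7E,10R,11R)-10-acetoxyverticilla-3,7,12(18)-trien-13-one, via β-tosyloxy ketone 43 (not isolated)
Conditions: Dess–Martin periodinane, NaHCO3, CH2Cl2, rt; then Et3N, rt
Reagents that add atoms: none
Why: Dess–Martin oxidation of C13-OH followed by E1cB elimination of tosylate from the beta-tosyloxy ketone generates the exocyclic enone exactly at C12=C18, the regiochemistry having been fixed in step 7.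

Step 32
Reactants: 44 (1R,3E,7E,10R,11R)-10-acetoxyverticilla-3,7,12(18)-trien-13-one
Product: 45 CNP0339728.1, (1R,3S,4S,7S,8S,10R,11R)-10-acetoxy-3,4:7,8-diepoxyverticill-12(18)-en-13-one
Conditions: m-CPBA (2.3 equiv), NaHCO3, CH2Cl2, 0 °C
Reagents that add atoms: 3-chloroperbenzoic acid, O=C(OO)c1cccc(Cl)c1
Why: Prilezhaev epoxidation in which the peracid transfers oxygen stereospecifically syn to the two electron-rich E-trisubstituted alkenes (the electron-poor enone is not attacked) and approaches each from the outer face of the crossed 1,5-diene conformation of the bridged macrocycle, which gives the (3S,4S) and (7S,8S) oxiranes.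

**Compound list**
1 | (tributylstannyl)methanol | CCCC[Sn](CCCC)(CCCC)CO | starting material
2 | 4-methoxybenzyl chloride | COc1ccc(CCl)cc1 | starting material
3 | tributyl{[(4-methoxybenzyl)oxy]methyl}stannane | CCCC[Sn](CCCC)(CCCC)COCc1ccc(OC)cc1 | intermediate
4 | 4,4-dimethylcyclohexane-1,3-dione | CC1(C)CCC(=O)CC1=O | starting material
5 | 3-isobutoxy-6,6-dimethylcyclohex-2-en-1-one | CC(C)COC1=CC(=O)C(C)(C)CC1 | intermediate
6 | [(4-methoxybenzyl)oxy]methyllithium | [Li]COCc1ccc(OC)cc1 | intermediate
7 | 3-isobutoxy-1-{[(4-methoxybenzyl)oxy]methyl}-6,6-dimethylcyclohex-2-en-1-ol (racemic carbinol adduct) | CC(C)COC1=CC(O)(COCc2ccc(OC)cc2)C(C)(C)CC1 | intermediate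
8 | 3-{[(4-methoxybenzyl)oxy]methyl}-4,4-dimethylcyclohex-2-en-1-one | O=C1C=C(COCc2ccc(OC)cc2)C(C)(C)CC1 | intermediate
9 | {[5-({[(4-methoxybenzyl)oxy]}methyl)-4,4-dimethylcyclohexa-1,5-dien-1-yl]oxy}trimethylsilane | C[Si](C)(C)OC1=CCC(C)(C)C(COCc2ccc(OC)cc2)=C1 | intermediate
10 | 3-{[(4-methoxybenzyl)oxy]methyl}-4,4-dimethylcyclohexa-2,5-dien-1-one | O=C1C=CC(C)(C)C(COCc2ccc(OC)cc2)=C1 | intermediate
11 | potassium trifluoro(vinyl)borate | C=C[B-](F)(F)F.[K+] | starting material
12 | (5S)-3-{[(4-methoxybenzyl)oxy]methyl}-4,4-dimethyl-5-vinylcyclohex-2-en-1-one | O=C1C=C(COCc2ccc(OC)cc2)C(C)(C)[C@H](C=C)C1 | intermediate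
13 | dimethyl(phenyl)silyl enol ether (C12=C13–OSi) of (3S,5S)-3-{[(4-methoxybenzyl)oxy]methyl}-4,4-dimethyl-5-vinylcyclohexanone, arms cis | C[Si](C)(c1ccccc1)OC1=C[C@H](COCc2ccc(OC)cc2)C(C)(C)[C@H](C=C)C1 | intermediate
14 | (2R,3S,5S)-2-(hydroxymethyl)-3-{[(4-methoxybenzyl)oxy]methyl}-4,4-dimethyl-5-vinylcyclohexan-1-one (C1 vinyl and C11 CH2OPMB cis; C12 CH2OH trans to the C11 arm) | OC[C@@H]1C(=O)C[C@@H](C=C)C(C)(C)[C@H]1COCc1ccc(OC)cc1 | intermediate
15 | (1R,2R,3S,5S)-2-(hydroxymethyl)-3-{[(4-methoxybenzyl)oxy]methyl}-4,4-dimethyl-5-vinylcyclohexan-1-ol (C13 OH axial, cis to the C12 CH2OH) | OC[C@@H]1[C@H](O)C[C@@H](C=C)C(C)(C)[C@H]1COCc1ccc(OC)cc1 | intermediate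
16 | 13,18-O-isopropylidene acetal of 15 (cis-fused 1,3-dioxane on ring A; C1 vinyl, C11 CH2OPMB) | CC1(C)OC[C@@H]2[C@H](O1)C[C@@H](C=C)C(C)(C)[C@H]2COCc1ccc(OC)cc1 | intermediate
17 | acetonide alcohol: as 16 with CH2OH (C10) on C11 | CC1(C)OC[C@@H]2[C@H](O1)C[C@@H](C=C)C(C)(C)[C@H]2CO | intermediate
18 | acetonide aldehyde: as 16 with CHO (C10) on C11 | CC1(C)OC[C@@H]2[C@H](O1)C[C@@H](C=C)C(C)(C)[C@H]2C=O | intermediate
19 | ethyl diazoacetate | CCOC(=O)C=[N+]=[N-] | starting material
20 | acetonide beta-keto ester: C11–C(=O)CH2CO2Et | CC1(C)OC[C@@H]2[C@H](O1)C[C@@H](C=C)C(C)(C)[C@H]2C(=O)CC(=O)OCC | intermediate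
21 | acetonide beta-hydroxy ester: C11–CH(OH)CH2CO2Et, carbinol C10 (R) | CC1(C)OC[C@@H]2[C@H](O1)C[C@@H](C=C)C(C)(C)[C@H]2[C@H](O)CC(=O)OCC | intermediate
22 | TBS ether of 21 | CC1(C)OC[C@@H]2[C@H](O1)C[C@@H](C=C)C(C)(C)[C@H]2[C@H](O[Si](C)(C)C(C)(C)C)CC(=O)OCC | intermediate
23 | beta-silyloxy aldehyde: C11–CH(OTBS)CH2CHO | CC1(C)OC[C@@H]2[C@H](O1)C[C@@H](C=C)C(C)(C)[C@H]2[C@H](O[Si](C)(C)C(C)(C)C)CC=O | intermediate
24 | terminal alkyne: C11–CH(OTBS)CH2C≡CH | CC1(C)OC[C@@H]2[C@H](O1)C[C@@H](C=C)C(C)(C)[C@H]2[C@H](O[Si](C)(C)C(C)(C)C)CC#C | intermediate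
25 | (E)-alkenyldimethylalane: C11–CH(OTBS)CH2C(CH3)=CH–AlMe2 | CC1(C)OC[C@@H]2[C@H](O1)C[C@@H](C=C)C(C)(C)[C@H]2[C@H](O[Si](C)(C)C(C)(C)C)C/C(C)=C/[Al](C)C | intermediate
26 | lithium (E)-alkenyl(butyl)dimethylalanate derived from 25 | CC1(C)OC[C@@H]2[C@H](O1)C[C@@H](C=C)C(C)(C)[C@H]2[C@H](O[Si](C)(C)C(C)(C)C)C/C(C)=C/[Al-](C)(C)CCCC.[Li+] | intermediate
27 | (E)-allylic alcohol: C11–CH(OTBS)CH2C(CH3)=CHCH2OH | CC1(C)OC[C@@H]2[C@H](O1)C[C@@H](C=C)C(C)(C)[C@H]2[C@H](O[Si](C)(C)C(C)(C)C)C/C(C)=C/CO | intermediate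
28 | (E)-allylic bromide: C6-Br analogue of 27 | CC1(C)OC[C@@H]2[C@H](O1)C[C@@H](C=C)C(C)(C)[C@H]2[C@H](O[Si](C)(C)C(C)(C)C)C/C(C)=C/CBr | intermediate
29 | (E)-allylic phenyl sulfone: C6-SO2Ph analogue of 27 | CC1(C)OC[C@@H]2[C@H](O1)C[C@@H](C=C)C(C)(C)[C@H]2[C@H](O[Si](C)(C)C(C)(C)C)C/C(C)=C/CS(=O)(=O)c1ccccc1 | intermediate
30 | B-alkyl-9-borabicyclo[3.3.1]nonane adduct of 29 (boron on C3) | CC1(C)OC[C@@H]2[C@H](O1)C[C@@H](CCB3C4CCCC3CCC4)C(C)(C)[C@H]2[C@H](O[Si](C)(C)C(C)(C)C)C/C(C)=C/CS(=O)(=O)c1ccccc1 | intermediate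
31 | primary alcohol: C1 arm CH2CH2OH, C11 arm as in 29 | CC1(C)OC[C@@H]2[C@H](O1)C[C@@H](CCO)C(C)(C)[C@H]2[C@H](O[Si](C)(C)C(C)(C)C)C/C(C)=C/CS(=O)(=O)c1ccccc1 | intermediate
32 | aldehyde: C1 arm CH2CHO | CC1(C)OC[C@@H]2[C@H](O1)C[C@@H](CC=O)C(C)(C)[C@H]2[C@H](O[Si](C)(C)C(C)(C)C)C/C(C)=C/CS(=O)(=O)c1ccccc1 | intermediate
33 | ethyl 2-(triphenyl-λ5-phosphanylidene)propanoate | CCOC(=O)C(C)=P(c1ccccc1)(c1ccccc1)c1ccccc1 | starting material
34 | (E)-enoate: C1 arm CH2CH=C(CH3)CO2Et | CC1(C)OC[C@@H]2[C@H](O1)C[C@@H](C/C=C(C)/C(=O)OCC)C(C)(C)[C@H]2[C@H](O[Si](C)(C)C(C)(C)C)C/C(C)=C/CS(=O)(=O)c1ccccc1 | intermediate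
35 | (E)-allylic alcohol: C1 arm CH2CH=C(CH3)CH2OH | CC1(C)OC[C@@H]2[C@H](O1)C[C@@H](C/C=C(C)/CO)C(C)(C)[C@H]2[C@H](O[Si](C)(C)C(C)(C)C)C/C(C)=C/CS(=O)(=O)c1ccccc1 | intermediate
36 | (E)-allylic bromide: C1 arm CH2CH=C(CH3)CH2Br | CC1(C)OC[C@@H]2[C@H](O1)C[C@@H](C/C=C(C)/CBr)C(C)(C)[C@H]2[C@H](O[Si](C)(C)C(C)(C)C)C/C(C)=C/CS(=O)(=O)c1ccccc1 | intermediate
37 | macrocyclic sulfone: 6-(phenylsulfonyl) derivative of 38, both C6 epimers | CC1(C)OC[C@@H]2[C@H](O1)C[C@H]3C/C=C(C)/CC(S(=O)(=O)c4ccccc4)/C=C(C)/C[C@@H](O[Si](C)(C)C(C)(C)C)[C@@H]2C3(C)C | intermediate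
38 | (3E,7E)-verticilla-3,7-diene carrying 10-OTBS and the 13,18-O-isopropylidene acetal (C1, C10, C11 as in 45) | CC1(C)OC[C@@H]2[C@H](O1)C[C@H]3C/C=C(C)/CC/C=C(C)/C[C@@H](O[Si](C)(C)C(C)(C)C)[C@@H]2C3(C)C | intermediate
39 | C10 alcohol from 38 | CC1(C)OC[C@@H]2[C@H](O1)C[C@H]3C/C=C(C)/CC/C=C(C)/C[C@@H](O)[C@@H]2C3(C)C | intermediate
40 | C10 acetate of 39 | CC1(C)OC[C@@H]2[C@H](O1)C[C@H]3C/C=C(C)/CC/C=C(C)/C[C@@H](OC(C)=O)[C@@H]2C3(C)C | intermediate
41 | (3E,7E)-10-acetoxyverticilla-3,7-diene-13,18-diol (C12 CH2OH trans to the C11–C10 bond; C13 OH cis to the C12 CH2OH) | OC[C@@H]1[C@H](O)C[C@H]2C/C=C(C)/CC/C=C(C)/C[C@@H](OC(C)=O)[C@@H]1C2(C)C | intermediate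
42 | 18-O-tosylate of 41 | Cc1ccc(cc1)S(=O)(=O)OC[C@@H]1[C@H](O)C[C@H]2C/C=C(C)/CC/C=C(C)/C[C@@H](OC(C)=O)[C@@H]1C2(C)C | intermediate
43 | beta-tosyloxy ketone: 13-oxo derivative of 42 | Cc1ccc(cc1)S(=O)(=O)OC[C@@H]1C(=O)C[C@H]2C/C=C(C)/CC/C=C(C)/C[C@@H](OC(C)=O)[C@@H]1C2(C)C | intermediate
44 | (1R,3E,7E,10R,11R)-10-acetoxyverticilla-3,7,12(18)-trien-13-one | C=C1C(=O)C[C@H]2C/C=C(C)/CC/C=C(C)/C[C@@H](OC(C)=O)[C@@H]1C2(C)C | intermediate
45 | CNP0339728.1, (1R,3S,4S,7S,8S,10R,11R)-10-acetoxy-3,4:7,8-diepoxyverticill-12(18)-en-13-one | C=C1C(=O)C[C@H]2C[C@@H]3O[C@@]3(C)CC[C@@H]3O[C@@]3(C)C[C@@H](OC(C)=O)[C@@H]1C2(C)C | target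

**Step count and risks**
Total steps: 32. Longest linear sequence: 31 steps, from 4 to 45 (steps 2 to 32); step 1 is a one-step side branch that makes 3.

The three steps most likely to fail:

Step 7 (tandem conjugate reduction and hydroxymethylation). The enone is beta,beta-disubstituted next to a quaternary carbon, so the copper hydride may be slow, and the cis relationship of the two arms rests on the facial argument alone. The fallback sets out from 12 and makes the same C12 enolate by electron transfer instead of hydride transfer. Li (2.1 equiv) in liquid NH3/THF with t-BuOH (1 equiv) at −78 °C reduces the enone with axial protonation at C11 (the same cis outcome), the limiting amount of lithium sparing the PMB ether. Me3SiCl/Et3N then traps the lithium enolate as the trimethylsilyl enol ether F1. Hydroxymethylation of F1 (aq. HCHO, Yb(OTf)3, THF) comes back to the route at 14.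

Step 25 (macrocyclisation). Oligomerisation, elimination of the allylic bromide, or strain in the bridged twelve-membered ring can defeat the sulfone alkylation. The fallback sets out from 35. ClCO2Me and pyridine give the allylic methyl carbonate F2. Slow addition of F2 to Pd(PPh3)4 (10 mol%) and Ph2PCH2CH2PPh2 in THF at 65 °C closes the ring by Tsuji–Trost allylic alkylation. Zerovalent palladium ionises the carbonate with loss of CO2, the methoxide so released deprotonates the allylic sulfone, and the carbanion attacks the primary terminus of the allylpalladium complex. This comes back to the route at 37.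

Step 32 (double epoxidation). The facial selectivity depends on the conformation of the macrocycle, and a mixture of diastereomeric bis-epoxides is possible. The fallback sets out from 41, before the enone is unveiled, and uses reagent control. Shi epoxidation with the L-fructose-derived ketone (the enantiomer of the usual D-fructose-derived catalyst) is run with Oxone (2KHSO5·KHSO4·K2SO4), K2CO3 and Bu4NHSO4 in MeCN/dimethoxymethane/aq. Na2B4O7 buffer at 0 °C. Its dioxirane should deliver oxygen to the faces of the E-trisubstituted alkenes that give (S,S)-oxiranes, affording the bis-epoxy diol F3. TsCl in pyridine gives the bis-epoxy tosylate F4. Dess–Martin oxidation followed by Et3N, through the bis-epoxy β-tosyloxy ketone F5, comes back at 45.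

Further compounds
F1 | step 7 | trimethylsilyl enol ether (C12=C13–OSiMe3) of (3S,5S)-3-{[(4-methoxybenzyl)oxy]methyl}-4,4-dimethyl-5-vinylcyclohexanone | C[Si](C)(C)OC1=C[C@H](COCc2ccc(OC)cc2)C(C)(C)[C@H](C=C)C1
F2 | step 25 | allylic methyl carbonate of 35 (C5-OCO2Me) | CC1(C)OC[C@@H]2[C@H](O1)C[C@@H](C/C=C(C)/COC(=O)OC)C(C)(C)[C@H]2[C@H](O[Si](C)(C)C(C)(C)C)C/C(C)=C/CS(=O)(=O)c1ccccc1
F3 | step 32 | bis-epoxy diol: (3S,4S,7S,8S)-diepoxide of 41 | OC[C@@H]1[C@H](O)C[C@H]2C[C@@H]3O[C@@]3(C)CC[C@@H]3O[C@@]3(C)C[C@@H](OC(C)=O)[C@@H]1C2(C)C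
F4 | step 32 | bis-epoxy tosylate: 18-O-tosylate of F3 | Cc1ccc(cc1)S(=O)(=O)OC[C@@H]1[C@H](O)C[C@H]2C[C@@H]3O[C@@]3(C)CC[C@@H]3O[C@@]3(C)C[C@@H](OC(C)=O)[C@@H]1C2(C)C
F5 | step 32 | bis-epoxy β-tosyloxy ketone: 13-oxo derivative of F4 | Cc1ccc(cc1)S(=O)(=O)OC[C@@H]1C(=O)C[C@H]2C[C@@H]3O[C@@]3(C)CC[C@@H]3O[C@@]3(C)C[C@@H](OC(C)=O)[C@@H]1C2(C)C
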